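**Plan**

- Retrosynthesis: cut the C18–O coumarate ester (back to a malonic half ester plus 4-hydroxybenzaldehyde) and take C15 back to a silyl-protected alcohol; then cut C9–C10 and C4–C5, which opens both carbocycles to an acyclic (2R,3R)-epoxy triene that ends in an allylsilane; then cut C6–C7 (allyl sulfone alkylation) and C8=C9 (Wittig).
- Forward: (S)-citronellol gives the C9 aldehyde and, by Wittig olefination, a 2-(silylmethyl)allyl bromide; this alkylates the 8-hydroxygeranyl sulfone dianion; desulfonylation and Sharpless epoxidation follow; one Lewis-acid event then closes ring A (C4–C5) and, last, ring B (C9–C10).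
- Enabling feature: ring B (C5–C10) carries its 8(17)-methylene exactly where a CH2SiMe3 group on C8 can end a cation–olefin cascade, and C4, C5=C10 and C8=C9 sit in the 1,5-diene spacing of a trans-decalin whose C18 CH2O group, C11 side chain and ring fusion are what a chair–chair fold delivers.
- Stereochemistry: C13 comes from (S)-citronellol; C3/C4 from the D-(−)-tartrate-controlled epoxidation of the (E)-allylic alcohol; C5, C10 and C9 are relayed from the oxirane through the chair–chair transition state and the geometry of the two trisubstituted alkenes.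
- Helpers removed later: sulfone (step 10), SiMe3 (step 13), C3–OH (step 15), silyl ethers (steps 16 and 17).

Key step: step 13

Remark: labdane numbering is used for all intermediates (C15 carboxyl carbon, C17 exocyclic methylene carbon, C18 the CH2O carbon on C4, C19 and C20 the methyl groups on C4 and C10); with it the target is the (4S,5S,9R,10S,13S) isomer.

**Route**

Step 1
Reactants: 1 (S)-citronellol
Product: 2 tert-butyl{[(3S)-3,7-dimethyloct-6-en-1-yl]oxy}dimethylsilane
Conditions: TBSCl, imidazole, CH2Cl2, rt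
Reagents that add atoms: tert-butyldimethylsilyl chloride, CC(C)(C)[Si](C)(C)Cl
Why: Standard silylation of the primary alcohol leaves the chiral-pool stereocentre (later C13) untouched and gives an ether that later serves as the latent C15 carboxyl group.

Step 2
Reactants: 2 tert-butyl{[(3S)-3,7-dimethyloct-6-en-1-yl]oxy}dimethylsilane
Product: 4 (4S)-6-[(tert-butyldimethylsilyl)oxy]-4-methylhexanal, via ozonide 3 (not isolated)
Conditions: O3, CH2Cl2, −78 °C; then PPh3, −78 °C to rt
Reagents that add atoms: ozone, [O-][O+]=O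
Why: Ozonolysis with reductive work-up cleaves the only alkene and should give the C9 aldehyde without affecting the remote stereocentre.

Step 3
Reactants: 5 ethyl (triphenyl-λ5-phosphanylidene)acetate; 6 (iodomethyl)trimethylsilane
Product: 8 ethyl 2-(triphenyl-λ5-phosphanylidene)-3-(trimethylsilyl)propanoate, via phosphonium iodide 7 (not isolated)
Conditions: MeCN, 80 °C; then DBU, CH2Cl2, 0 °C
Reagents that add atoms: none
Why: C-alkylation of a stabilized phosphorus ylide by a primary iodide, then deprotonation of the phosphonium salt with a non-nucleophilic amidine base (which avoids attack at silicon), should give the α-(silylmethyl) ylide.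

Step 4
Reactants: 4 (4S)-6-[(tert-butyldimethylsilyl)oxy]-4-methylhexanal; 8 ethyl 2-(triphenyl-λ5-phosphanylidene)-3-(trimethylsilyl)propanoate
Product: 9 ethyl (2Z,6S)-8-[(tert-butyldimethylsilyl)oxy]-6-methyl-2-[(trimethylsilyl)methyl]oct-2-enoate
Conditions: toluene, 90 °C
Reagents that add atoms: none
Why: Wittig olefination with an α-branched ester-stabilized ylide places the ester trans to the aldehyde-derived chain, which sets the C8=C9 geometry with CH2SiMe3 cis to C11 (Z by the CIP rules because silicon outranks oxygen).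

Step 5
Reactants: 9 ethyl (2Z,6S)-8-[(tert-butyldimethylsilyl)oxy]-6-methyl-2-[(trimethylsilyl)methyl]oct-2-enoate
Product: 10 (2Z,6S)-8-[(tert-butyldimethylsilyl)oxy]-6-methyl-2-[(trimethylsilyl)methyl]oct-2-en-1-ol
Conditions: i-Bu2AlH, CH2Cl2, −78 °C; aq. potassium sodium tartrate
Reagents that add atoms: none
Why: 1,2-Reduction of the enoate by the aluminium hydride at low temperature should give the allylic alcohol without isomerizing the alkene or touching the allylsilane and the silyl ether.

Step 6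
Reactants: 10 (2Z,6S)-8-[(tert-butyldimethylsilyl)oxy]-6-methyl-2-[(trimethylsilyl)methyl]oct-2-en-1-ol
Product: 12 {[(3S,6E)-7-(bromomethyl)-3-methyl-8-(trimethylsilyl)oct-6-en-1-yl]oxy}(tert-butyl)dimethylsilane, via allylic mesylate 11 (not isolated)
Conditions: MsCl, Et3N, THF, −40 °C; then LiBr, −40 to 0 °C
Reagents that add atoms: lithium bromide, [Li+].[Br-]
Why: Mesylation and in situ SN2 displacement by bromide at the primary allylic carbon is a mild route to the allylic bromide and keeps the alkene geometry (2-(silylmethyl)allyl halides are stable, isolable compounds).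

Step 7
Reactants: 13 geranyl bromide
Product: 14 geranyl phenyl sulfone
Conditions: PhSO2Na, DMF, rt
Reagents that add atoms: sodium benzenesulfinate, [Na+].[O-]S(=O)c1ccccc1
Why: S-Alkylation of the sulfinate by the primary allylic bromide (SN2) gives the sulfone with the (E)-alkene unchanged.

Step 8
Reactants: 14 geranyl phenyl sulfone
Product: 15 (2E,6E)-2,6-dimethyl-8-(phenylsulfonyl)octa-2,6-dien-1-ol
Conditions: SeO2 (cat.), t-BuOOH, salicylic acid (cat.), CH2Cl2, rt
Reagents that add atoms: tert-butyl hydroperoxide, CC(C)(C)OO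
Why: Allylic oxidation by SeO2 (ene reaction, then [2,3]-sigmatropic shift) attacks the electron-rich terminal alkene in preference to the sulfone-deactivated one and is selective for the (E)-methyl group, which fixes the geometry that later makes C18 equatorial.

Step 9
Reactants: 15 (2E,6E)-2,6-dimethyl-8-(phenylsulfonyl)octa-2,6-dien-1-ol; 12 {[(3S,6E)-7-(bromomethyl)-3-methyl-8-(trimethylsilyl)oct-6-en-1-yl]oxy}(tert-butyl)dimethylsilane
Product: 17 (2E,6E,10Z,14S)-16-[(tert-butyldimethylsilyl)oxy]-2,6,14-trimethyl-8-(phenylsulfonyl)-10-[(trimethylsilyl)methyl]hexadeca-2,6,10-trien-1-ol (both C8 epimers), via sulfone dianion 16 (not isolated)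
Conditions: n-BuLi (2.1 equiv), THF–DMPU, −78 °C; then 12, −78 to −40 °C
Reagents that add atoms: none
Why: In this allyl sulfone alkylation the α-sulfonyl carbanion of the dianion is far more nucleophilic than the lithium alkoxide and should attack the primary allylic bromide in SN2 fashion to form the C6–C7 bond; the new sulfone-bearing stereocentre is of no consequence because it is removed in step 10.

Step 10
Reactants: 17 (2E,6E,10Z,14S)-16-[(tert-butyldimethylsilyl)oxy]-2,6,14-trimethyl-8-(phenylsulfonyl)-10-[(trimethylsilyl)methyl]hexadeca-2,6,10-trien-1-ol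
Product: 18 (2E,6E,10Z,14S)-16-[(tert-butyldimethylsilyl)oxy]-2,6,14-trimethyl-10-[(trimethylsilyl)methyl]hexadeca-2,6,10-trien-1-ol
Conditions: PdCl2(dppp) (cat.; dppp = Ph2P(CH2)3PPh2), LiBHEt3, THF, 0 °C
Reagents that add atoms: none
Why: In this palladium-catalysed reductive desulfonylation, zerovalent palladium ionizes the allylic C–S bond and hydride is delivered to the less substituted allyl terminus (C6), so the (E)-C5=C10 alkene should keep its position and geometry.

Step 11
Reactants: 18 (2E,6E,10Z,14S)-16-[(tert-butyldimethylsilyl)oxy]-2,6,14-trimethyl-10-[(trimethylsilyl)methyl]hexadeca-2,6,10-trien-1-ol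
Product: 19 [(2R,3R)-3-{(3E,7Z,11S)-13-[(tert-butyldimethylsilyl)oxy]-3,11-dimethyl-7-[(trimethylsilyl)methyl]trideca-3,7-dien-1-yl}-2-methyloxiran-2-yl]methanol
Conditions: Ti(OiPr)4 (cat.), D-(−)-diethyl tartrate, t-BuOOH, 4 Å molecular sieves, CH2Cl2, −20 °C
Reagents that add atoms: tert-butyl hydroperoxide, CC(C)(C)OO
Why: Sharpless asymmetric epoxidation reacts only at the alkene of the allylic alcohol, and the D-(−)-tartrate ligand should deliver oxygen to the face that gives the (2R,3R)-oxirane (later C4 and C3 of ring A).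

Step 12
Reactants: 19 [(2R,3R)-3-{(3E,7Z,11S)-13-[(tert-butyldimethylsilyl)oxy]-3,11-dimethyl-7-[(trimethylsilyl)methyl]trideca-3,7-dien-1-yl}-2-methyloxiran-2-yl]methanol
Product: 20 tert-butyl({(2R,3R)-3-[(3E,7Z,11S)-13-[(tert-butyldimethylsilyl)oxy]-3,11-dimethyl-7-[(trimethylsilyl)methyl]trideca-3,7-dien-1-yl]-2-methyloxiran-2-yl}methoxy)diphenylsilane
Conditions: TBDPSCl, imidazole, DMAP (cat.), CH2Cl2, rt
Reagents that add atoms: tert-butyl(chloro)diphenylsilane, CC(C)(C)[Si](Cl)(c1ccccc1)c1ccccc1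
Why: Silylation with the bulky TBDPS group masks the primary alcohol, disfavours chelation of the Lewis acid between the two oxygens and is orthogonal to the TBS ether at C15.

Step 13
Reactants: 20 tert-butyl({(2R,3R)-3-[(3E,7Z,11S)-13-[(tert-butyldimethylsilyl)oxy]-3,11-dimethyl-7-[(trimethylsilyl)methyl]trideca-3,7-dien-1-yl]-2-methyloxiran-2-yl}methoxy)diphenylsilane
Product: 21 (3R,4S,5S,9R,10S,13S)-15-[(tert-butyldimethylsilyl)oxy]-18-[(tert-butyldiphenylsilyl)oxy]labd-8(17)-en-3-ol
Conditions: MeAlCl2, CH2Cl2, −78 °C; aq. NaHCO3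
Reagents that add atoms: none
Why: MeAlCl2 coordinates the oxirane oxygen, the tertiary C4–O bond is attacked from the back by the C5=C10 π bond, the resulting C10 cation is captured by C9 of the allylsilane, and loss of the silyl group from the β-silyl cation at C8 leaves the 8(17)-methylene; the closest known reaction type is the Lewis-acid-promoted, epoxide-initiated and allylsilane-terminated cation–olefin polycyclization. Ring A closes by 6-endo opening of the oxirane at C4 anti to the leaving oxygen, and ring B, closed last, by 6-endo attack of the C8=C9 bond on C10, both through chair-like arrays. C4 is set by inversion at the oxirane carbon, so the former (E)-CH2OTBDPS group becomes equatorial and the methyl group axial; C3 keeps its oxirane configuration with the oxygen equatorial; C5 and C10 follow from anti addition across the (E)-C5=C10 bond (trans fusion, axial C10 methyl); C9 follows from the C8=C9 geometry, in which C7 and C11 are trans, so the side chain is equatorial. The absolute sense of the fold is dictated by the (2R,3R)-oxirane, because only one chair–chair array allows backside attack at C4 with the C3–O bond equatorial, and the remote C13 centre plays no part. The step needs ionization at C4 and not at C3 and a clean end of the cascade: the first is secured by the tertiary nature of C4 and the bulky, poorly chelating silyl ether on C18, the second by the β-silicon effect, which makes C9 the nucleophilic carbon and should give only the exocyclic alkene.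

Step 14
Reactants: 21 (3R,4S,5S,9R,10S,13S)-15-[(tert-butyldimethylsilyl)oxy]-18-[(tert-butyldiphenylsilyl)oxy]labd-8(17)-en-3-ol
Product: 22 O-{(3R,4S,5S,9R,10S,13S)-15-[(tert-butyldimethylsilyl)oxy]-18-[(tert-butyldiphenylsilyl)oxy]labd-8(17)-en-3-yl} 1H-imidazole-1-carbothioate
Conditions: 1,1'-thiocarbonyldiimidazole, DMAP (cat.), toluene, 100 °C
Reagents that add atoms: 1,1'-thiocarbonyldiimidazole, S=C(n1ccnc1)n1ccnc1
Why: Thioacylation of the hindered equatorial C3 hydroxyl under neutral conditions (no alkoxide, hence no silyl migration from O18) prepares the substrate for radical deoxygenation.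

Step 15
Reactants: 22 O-{(3R,4S,5S,9R,10S,13S)-15-[(tert-butyldimethylsilyl)oxy]-18-[(tert-butyldiphenylsilyl)oxy]labd-8(17)-en-3-yl} 1H-imidazole-1-carbothioate
Product: 23 (4S,5S,9R,10S,13S)-15-[(tert-butyldimethylsilyl)oxy]-18-[(tert-butyldiphenylsilyl)oxy]labd-8(17)-ene
Conditions: Bu3SnH, AIBN (cat.), toluene, 110 °C
Reagents that add atoms: none
Why: In this Barton–McCombie deoxygenation the tin radical adds to sulfur, β-scission gives the secondary C3 radical, and hydrogen transfer from Bu3SnH removes the helper oxygen without touching any stereocentre that remains in the target.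

Step 16
Reactants: 23 (4S,5S,9R,10S,13S)-15-[(tert-butyldimethylsilyl)oxy]-18-[(tert-butyldiphenylsilyl)oxy]labd-8(17)-ene
Product: 26 (4S,5S,9R,10S,13S)-18-[(tert-butyldiphenylsilyl)oxy]labd-8(17)-en-15-oic acid, via primary alcohol 24 (not isolated), via aldehyde 25 (not isolated)
Conditions: CrO3, H2SO4, H2O, acetone, 0 °C
Reagents that add atoms: water, O
Why: Jones oxidation in aqueous acidic acetone cleaves the unhindered primary TBS ether and oxidizes the freed alcohol through the aldehyde hydrate to the acid, while the hindered neopentyl TBDPS ether, the 1,1-disubstituted alkene and the stereocentres should survive.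

Step 17
Reactants: 26 (4S,5S,9R,10S,13S)-18-[(tert-butyldiphenylsilyl)oxy]labd-8(17)-en-15-oic acid
Product: 27 (4S,5S,9R,10S,13S)-18-hydroxylabd-8(17)-en-15-oic acid
Conditions: Bu4NF (excess), THF, 40 °C
Reagents that add atoms: none
Why: Fluoride cleaves the Si–O bond of the neopentyl silyl ether, and the carboxylate is inert under these conditions.

Step 18
Reactants: 27 (4S,5S,9R,10S,13S)-18-hydroxylabd-8(17)-en-15-oic acid; 28 Meldrum's acid
Product: 29 (4S,5S,9R,10S,13S)-18-[(carboxyacetyl)oxy]labd-8(17)-en-15-oic acid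
Conditions: toluene, 100 °C
Reagents that add atoms: none
Why: Thermal alcoholysis of Meldrum's acid by the primary alcohol gives the malonic half ester with loss of acetone, and the C15 carboxylic acid is not a competent nucleophile here.

Step 19
Reactants: 29 (4S,5S,9R,10S,13S)-18-[(carboxyacetyl)oxy]labd-8(17)-en-15-oic acid; 30 4-hydroxybenzaldehyde
Product: 31 (4S,5S,9R,10S,13S)-18-{[(2E)-3-(4-hydroxyphenyl)prop-2-enoyl]oxy}labd-8(17)-en-15-oic acid (CNP0389065.1)
Conditions: pyridine, piperidine (cat.), 60 °C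
Reagents that add atoms: none
Why: Knoevenagel–Doebner condensation of the malonic half ester with the aldehyde and decarboxylative elimination should give the (E)-4-hydroxycinnamate directly, so that neither the phenol nor the C15 acid needs protection.

**Compound list**

1 | (S)-citronellol, (3S)-3,7-dimethyloct-6-en-1-ol | CC(C)=CCC[C@H](C)CCO | starting material
2 | tert-butyl{[(3S)-3,7-dimethyloct-6-en-1-yl]oxy}dimethylsilane | CC(C)=CCC[C@H](C)CCO[Si](C)(C)C(C)(C)C | intermediate
3 | ozonide of 2, 5-{(3S)-5-[(tert-butyldimethylsilyl)oxy]-3-methylpentyl}-3,3-dimethyl-1,2,4-trioxolane | CC1(C)OOC(CC[C@H](C)CCO[Si](C)(C)C(C)(C)C)O1 | intermediate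
4 | (4S)-6-[(tert-butyldimethylsilyl)oxy]-4-methylhexanal | O=CCC[C@H](C)CCO[Si](C)(C)C(C)(C)C | intermediate
5 | ethyl (triphenyl-λ5-phosphanylidene)acetate | CCOC(=O)C=P(c1ccccc1)(c1ccccc1)c1ccccc1 | starting material
6 | (iodomethyl)trimethylsilane | C[Si](C)(C)CI | starting material
7 | [1-ethoxy-1-oxo-3-(trimethylsilyl)propan-2-yl]triphenylphosphonium iodide | CCOC(=O)C(C[Si](C)(C)C)[P+](c1ccccc1)(c1ccccc1)c1ccccc1.[I-] | intermediate
8 | ethyl 2-(triphenyl-λ5-phosphanylidene)-3-(trimethylsilyl)propanoate | CCOC(=O)C(C[Si](C)(C)C)=P(c1ccccc1)(c1ccccc1)c1ccccc1 | intermediate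
9 | ethyl (2Z,6S)-8-[(tert-butyldimethylsilyl)oxy]-6-methyl-2-[(trimethylsilyl)methyl]oct-2-enoate | CCOC(=O)/C(C[Si](C)(C)C)=C/CC[C@H](C)CCO[Si](C)(C)C(C)(C)C | intermediate
10 | (2Z,6S)-8-[(tert-butyldimethylsilyl)oxy]-6-methyl-2-[(trimethylsilyl)methyl]oct-2-en-1-ol | OC/C(C[Si](C)(C)C)=C/CC[C@H](C)CCO[Si](C)(C)C(C)(C)C | intermediate
11 | (2Z,6S)-8-[(tert-butyldimethylsilyl)oxy]-6-methyl-2-[(trimethylsilyl)methyl]oct-2-en-1-yl methanesulfonate | CS(=O)(=O)OC/C(C[Si](C)(C)C)=C/CC[C@H](C)CCO[Si](C)(C)C(C)(C)C | intermediate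
12 | {[(3S,6E)-7-(bromomethyl)-3-methyl-8-(trimethylsilyl)oct-6-en-1-yl]oxy}(tert-butyl)dimethylsilane | BrC/C(C[Si](C)(C)C)=C/CC[C@H](C)CCO[Si](C)(C)C(C)(C)C | intermediate
13 | geranyl bromide, (2E)-1-bromo-3,7-dimethylocta-2,6-diene | CC(C)=CCC/C(C)=C/CBr | starting material
14 | geranyl phenyl sulfone, {[(2E)-3,7-dimethylocta-2,6-dien-1-yl]sulfonyl}benzene | CC(C)=CCC/C(C)=C/CS(=O)(=O)c1ccccc1 | intermediate
15 | (2E,6E)-2,6-dimethyl-8-(phenylsulfonyl)octa-2,6-dien-1-ol | OC/C(C)=C/CC/C(C)=C/CS(=O)(=O)c1ccccc1 | intermediate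
16 | dilithio derivative of 15 (lithium alkoxide, α-sulfonyl carbanion) | [Li]OC/C(C)=C/CC/C(C)=C/C([Li])S(=O)(=O)c1ccccc1 | intermediate
17 | (2E,6E,10Z,14S)-16-[(tert-butyldimethylsilyl)oxy]-2,6,14-trimethyl-8-(phenylsulfonyl)-10-[(trimethylsilyl)methyl]hexadeca-2,6,10-trien-1-ol, both C8 epimers | OC/C(C)=C/CC/C(C)=C/C(C/C(C[Si](C)(C)C)=C/CC[C@H](C)CCO[Si](C)(C)C(C)(C)C)S(=O)(=O)c1ccccc1 | intermediate
18 | (2E,6E,10Z,14S)-16-[(tert-butyldimethylsilyl)oxy]-2,6,14-trimethyl-10-[(trimethylsilyl)methyl]hexadeca-2,6,10-trien-1-ol | OC/C(C)=C/CC/C(C)=C/CC/C(C[Si](C)(C)C)=C/CC[C@H](C)CCO[Si](C)(C)C(C)(C)C | intermediate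
19 | [(2R,3R)-3-{(3E,7Z,11S)-13-[(tert-butyldimethylsilyl)oxy]-3,11-dimethyl-7-[(trimethylsilyl)methyl]trideca-3,7-dien-1-yl}-2-methyloxiran-2-yl]methanol | OC[C@@]1(C)O[C@@H]1CC/C(C)=C/CC/C(C[Si](C)(C)C)=C/CC[C@H](C)CCO[Si](C)(C)C(C)(C)C | intermediate
20 | tert-butyl({(2R,3R)-3-[(3E,7Z,11S)-13-[(tert-butyldimethylsilyl)oxy]-3,11-dimethyl-7-[(trimethylsilyl)methyl]trideca-3,7-dien-1-yl]-2-methyloxiran-2-yl}methoxy)diphenylsilane | CC(C)(C)[Si](c2ccccc2)(c3ccccc3)OC[C@@]1(C)O[C@@H]1CC/C(C)=C/CC/C(C[Si](C)(C)C)=C/CC[C@H](C)CCO[Si](C)(C)C(C)(C)C | intermediate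
21 | (3R,4S,5S,9R,10S,13S)-15-[(tert-butyldimethylsilyl)oxy]-18-[(tert-butyldiphenylsilyl)oxy]labd-8(17)-en-3-ol (trans-decalin; 3-OH, C18 and the C9 chain equatorial; C19 and C20 axial on the same face) | C=C1CC[C@@H]2[C@@](C)(CO[Si](c3ccccc3)(c4ccccc4)C(C)(C)C)[C@H](O)CC[C@@]2(C)[C@@H]1CC[C@H](C)CCO[Si](C)(C)C(C)(C)C | intermediate
22 | O-{(3R,4S,5S,9R,10S,13S)-15-[(tert-butyldimethylsilyl)oxy]-18-[(tert-butyldiphenylsilyl)oxy]labd-8(17)-en-3-yl} 1H-imidazole-1-carbothioate | C=C1CC[C@@H]2[C@@](C)(CO[Si](c3ccccc3)(c4ccccc4)C(C)(C)C)[C@H](OC(=S)n5ccnc5)CC[C@@]2(C)[C@@H]1CC[C@H](C)CCO[Si](C)(C)C(C)(C)C | intermediate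
23 | (4S,5S,9R,10S,13S)-15-[(tert-butyldimethylsilyl)oxy]-18-[(tert-butyldiphenylsilyl)oxy]labd-8(17)-ene | C=C1CC[C@@H]2[C@@](C)(CO[Si](c3ccccc3)(c4ccccc4)C(C)(C)C)CCC[C@@]2(C)[C@@H]1CC[C@H](C)CCO[Si](C)(C)C(C)(C)C | intermediate
24 | (4S,5S,9R,10S,13S)-18-[(tert-butyldiphenylsilyl)oxy]labd-8(17)-en-15-ol | C=C1CC[C@@H]2[C@@](C)(CO[Si](c3ccccc3)(c4ccccc4)C(C)(C)C)CCC[C@@]2(C)[C@@H]1CC[C@H](C)CCO | intermediate
25 | (4S,5S,9R,10S,13S)-18-[(tert-butyldiphenylsilyl)oxy]labd-8(17)-en-15-al | C=C1CC[C@@H]2[C@@](C)(CO[Si](c3ccccc3)(c4ccccc4)C(C)(C)C)CCC[C@@]2(C)[C@@H]1CC[C@H](C)CC=O | intermediate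
26 | (4S,5S,9R,10S,13S)-18-[(tert-butyldiphenylsilyl)oxy]labd-8(17)-en-15-oic acid | C=C1CC[C@@H]2[C@@](C)(CO[Si](c3ccccc3)(c4ccccc4)C(C)(C)C)CCC[C@@]2(C)[C@@H]1CC[C@H](C)CC(=O)O | intermediate
27 | (4S,5S,9R,10S,13S)-18-hydroxylabd-8(17)-en-15-oic acid | C=C1CC[C@@H]2[C@@](C)(CO)CCC[C@@]2(C)[C@@H]1CC[C@H](C)CC(=O)O | intermediate
28 | Meldrum's acid, 2,2-dimethyl-1,3-dioxane-4,6-dione | CC1(C)OC(=O)CC(=O)O1 | starting material
29 | (4S,5S,9R,10S,13S)-18-[(carboxyacetyl)oxy]labd-8(17)-en-15-oic acid | C=C1CC[C@@H]2[C@@](C)(COC(=O)CC(=O)O)CCC[C@@]2(C)[C@@H]1CC[C@H](C)CC(=O)O | intermediate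
30 | 4-hydroxybenzaldehyde | O=Cc1ccc(O)cc1 | starting material
31 | (4S,5S,9R,10S,13S)-18-{[(2E)-3-(4-hydroxyphenyl)prop-2-enoyl]oxy}labd-8(17)-en-15-oic acid | C=C1CC[C@@H]2[C@@](C)(COC(=O)/C=C/c3ccc(O)cc3)CCC[C@@]2(C)[C@@H]1CC[C@H](C)CC(=O)O | target

**Step count and risks**

Total steps: 19. Longest linear sequence: 16 steps (steps 1, 2, 4, 5, 6 and 9 to 19, from (S)-citronellol).

Steps most likely to fail:

Step 13. The oxirane may ionize in the wrong direction (1,2-hydride shift to a C3 ketone, or attack of the alkene at C3), or the cascade may stop after ring A because the CH2OSi group disfavours positive charge at C4. The fallback moves the closure to a radical manifold that does not depend on the electron demand at C4. It sets out from 2 and returns at 21.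
- Allylic oxidation of 2 (SeO2 cat., t-BuOOH) should give (2E,6S)-8-[(tert-butyldimethylsilyl)oxy]-2,6-dimethyloct-2-en-1-ol F1.
- CBr4 and PPh3 convert it into the allylic bromide F2.
- Alkylation of dianion 16 with F2 gives the hydroxy sulfone F3.
- PdCl2(dppp) and LiBHEt3 give the triene alcohol F4.
- Sharpless epoxidation with D-(−)-diethyl tartrate gives the epoxy alcohol F5, and TBDPSCl gives its silyl ether F6.
- Cp2TiCl (2.2 equiv, a chloride of trivalent titanium made from Cp2TiCl2 and Mn dust, THF, rt) then opens the oxirane homolytically to the tertiary C4 radical. 6-endo, 6-endo radical cyclization through the same chair–chair fold and β-hydride elimination from the C8 alkyltitanium species should give the 8(17)-alkene, which is 21.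
- In this manifold C4 is a planar radical, so its configuration would rest only on the equatorial preference of the CH2OTBDPS group, and a C4 epimer may have to be separated.

Step 9. O-alkylation may compete, the product may transfer a proton to the dianion, or the 2-(silylmethyl)allyl bromide may undergo SN2′ attack or elimination; the reduction in step 10 may also transpose the alkene. The fallback forms C6–C7 by a direct allyl–allyl coupling without a sulfone. It sets out from bromide 12 and returns at 18.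
- Commercial geranyl chloride is oxidized (SeO2 cat., t-BuOOH) to (2E,6E)-8-chloro-2,6-dimethylocta-2,6-dien-1-ol F7 and silylated (Et3SiCl, imidazole) to its triethylsilyl ether F8.
- Reactive barium (from BaI2 and lithium biphenylide, THF, −78 °C) converts F8 into the allylbarium chloride F9.
- F9 should couple with 12 α to α with retention of both alkene geometries to give the triethylsilyl ether of 18, F10.
- PPTS in MeOH at 0 °C removes the triethylsilyl group without touching the TBS ether and gives 18, so steps 9 and 10 are not needed.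

Step 4. The bulky α-branched ylide may react sluggishly, geometric purity may erode, or the ylide may lose its silyl group. The fallback builds the alkene by carbometalation of an alkyne. It sets out from aldehyde 4 and returns at 10.
- CBr4 and PPh3 give the dibromoalkene F11 (Corey–Fuchs reaction).
- n-BuLi (2.1 equiv, THF, −78 °C) gives the lithium acetylide F12, which is trapped with paraformaldehyde as the propargylic alcohol F13.
- Me3SiCH2MgCl (3 equiv) with CuI (cat.) in THF then adds across the alkyne in an anti sense under the direction of the magnesium alkoxide. The CH2SiMe3 group goes to the carbon next to CH2OH and hydrogen (after protonation) ends cis to CH2OH, which is the geometry of 10.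

**Further compounds**

F1 | step 13 | (2E,6S)-8-[(tert-butyldimethylsilyl)oxy]-2,6-dimethyloct-2-en-1-ol | OC/C(C)=C/CC[C@H](C)CCO[Si](C)(C)C(C)(C)C
F2 | step 13 | {[(3S,6E)-8-bromo-3,7-dimethyloct-6-en-1-yl]oxy}(tert-butyl)dimethylsilane | BrC/C(C)=C/CC[C@H](C)CCO[Si](C)(C)C(C)(C)C
F3 | step 13 | (2E,6E,10E,14S)-16-[(tert-butyldimethylsilyl)oxy]-2,6,10,14-tetramethyl-8-(phenylsulfonyl)hexadeca-2,6,10-trien-1-ol, both C8 epimers | OC/C(C)=C/CC/C(C)=C/C(C/C(C)=C/CC[C@H](C)CCO[Si](C)(C)C(C)(C)C)S(=O)(=O)c1ccccc1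
F4 | step 13 | (2E,6E,10E,14S)-16-[(tert-butyldimethylsilyl)oxy]-2,6,10,14-tetramethylhexadeca-2,6,10-trien-1-ol | OC/C(C)=C/CC/C(C)=C/CC/C(C)=C/CC[C@H](C)CCO[Si](C)(C)C(C)(C)C
F5 | step 13 | [(2R,3R)-3-{(3E,7E,11S)-13-[(tert-butyldimethylsilyl)oxy]-3,7,11-trimethyltrideca-3,7-dien-1-yl}-2-methyloxiran-2-yl]methanol | OC[C@@]1(C)O[C@@H]1CC/C(C)=C/CC/C(C)=C/CC[C@H](C)CCO[Si](C)(C)C(C)(C)C
F6 | step 13 | tert-butyl({(2R,3R)-3-[(3E,7E,11S)-13-[(tert-butyldimethylsilyl)oxy]-3,7,11-trimethyltrideca-3,7-dien-1-yl]-2-methyloxiran-2-yl}methoxy)diphenylsilane | CC(C)(C)[Si](c2ccccc2)(c3ccccc3)OC[C@@]1(C)O[C@@H]1CC/C(C)=C/CC/C(C)=C/CC[C@H](C)CCO[Si](C)(C)C(C)(C)C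
F7 | step 9 | (2E,6E)-8-chloro-2,6-dimethylocta-2,6-dien-1-ol | OC/C(C)=C/CC/C(C)=C/CCl
F8 | step 9 | {[(2E,6E)-8-chloro-2,6-dimethylocta-2,6-dien-1-yl]oxy}triethylsilane | CC[Si](CC)(CC)OC/C(C)=C/CC/C(C)=C/CCl
F9 | step 9 | chloro{(2E,6E)-3,7-dimethyl-8-[(triethylsilyl)oxy]octa-2,6-dien-1-yl}barium | CC[Si](CC)(CC)OC/C(C)=C/CC/C(C)=C/C[Ba]Cl
F10 | step 9 | triethylsilyl ether of 18 | CC[Si](CC)(CC)OC/C(C)=C/CC/C(C)=C/CC/C(C[Si](C)(C)C)=C/CC[C@H](C)CCO[Si](C)(C)C(C)(C)C
F11 | step 4 | tert-butyl{[(3S)-7,7-dibromo-3-methylhept-6-en-1-yl]oxy}dimethylsilane | BrC(Br)=CCC[C@H](C)CCO[Si](C)(C)C(C)(C)C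
F12 | step 4 | lithium (5S)-7-[(tert-butyldimethylsilyl)oxy]-5-methylhept-1-yn-1-ide | [Li]C#CCC[C@H](C)CCO[Si](C)(C)C(C)(C)C
F13 | step 4 | (6S)-8-[(tert-butyldimethylsilyl)oxy]-6-methyloct-2-yn-1-ol | OCC#CCC[C@H](C)CCO[Si](C)(C)C(C)(C)C
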